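**Retrosynthetic overview**

1. The strategy rests on ring C of the flavonol: O1 is bonded to C2 and a hydroxyl sits on C3 across the C2=C3 bond beside the C4 carbonyl, the pattern left when the alkene of a 2'-hydroxychalcone is oxidised.
2. Target ⇒ 3-hydroxy-5,6,7,8,4'-pentamethoxyflavone: the 5-methoxyl, peri to the C4 carbonyl, is the one ether that can be cleaved selectively at the end.
3. Flavonol ⇒ 2'-hydroxy-3',4',5',6',4-pentamethoxychalcone by breaking O1–C2 and C3–O (Algar–Flynn–Oyamada closure). Ring C is the only ring made; rings A and B are bought as benzenes.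
4. Chalcone ⇒ 4-methoxybenzaldehyde + 2'-hydroxy-3',4',5',6'-tetramethoxyacetophenone (Claisen–Schmidt). The ketone ⇒ pentamethoxybenzene + acetyl chloride (Friedel–Crafts with ortho-demethylation). Pentamethoxybenzene ⇒ 2,6-dimethoxy-1,4-benzoquinone (Thiele–Winter acetoxylation, then hydrolysis–methylation).

Key step: step 5

Remark on the chemistry: the target is achiral; the transient trans-dihydroflavonol of the key step is racemic and is drawn as its (2R,3R) enantiomer.

**Route**

Step 1
Reactants: 1 2,6-dimethoxy-1,4-benzoquinone
Product: 2 3,5-dimethoxybenzene-1,2,4-triyl triacetate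
Conditions: Ac2O, cat. conc. H2SO4, 25–40 °C; then ice-water
Reagents that add atoms: acetic anhydride CC(=O)OC(C)=O
Why: Thiele–Winter acetoxylation, in which the acid-activated quinone takes acetate by conjugate addition at one of its two symmetry-equivalent unsubstituted ring carbons and the acetoxyhydroquinone so formed is acetylated in the same flask, so only one regioisomer is possible.

Step 2
Reactants: 2 3,5-dimethoxybenzene-1,2,4-triyl triacetate
Product: 4 1,2,3,4,5-pentamethoxybenzene, via 3,5-dimethoxybenzene-1,2,4-triol 3 (not isolated)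
Conditions: Me2SO4 (excess), NaOH aq, MeOH, Na2S2O4 (trace), N2, 0 °C to reflux
Reagents that add atoms: dimethyl sulfate COS(=O)(=O)OC
Why: Saponification of the three aryl acetates and Williamson O-methylation of the phenoxides as they are released, run under N2 with dithionite so that the air-sensitive triol does not accumulate.

Step 3
Reactants: 4 1,2,3,4,5-pentamethoxybenzene; 5 acetyl chloride
Product: 7 1-(2-hydroxy-3,4,5,6-tetramethoxyphenyl)ethan-1-one, via 2,3,4,5,6-pentamethoxyacetophenone 6 (not isolated)
Conditions: AcCl (1.2 equiv), AlCl3 (2.5 equiv), Et2O, 0 °C to rt; then ice-water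
Reagents that add atoms: none
Why: Friedel–Crafts acylation at the only free position of the electron-rich arene, after which AlCl3 chelated between the new carbonyl and a flanking methoxyl cleaves that O–CH3 bond (chloride SN2 at methyl); the two ortho methoxyls of 6 are equivalent, so one hydroxyketone results, and its aluminium phenoxide chelate should resist a second cleavage.

Step 4
Reactants: 7 1-(2-hydroxy-3,4,5,6-tetramethoxyphenyl)ethan-1-one; 8 4-methoxybenzaldehyde
Product: 9 (E)-1-(2-hydroxy-3,4,5,6-tetramethoxyphenyl)-3-(4-methoxyphenyl)prop-2-en-1-one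
Conditions: KOH (50% aq), EtOH, rt; then dil. HCl
Reagents that add atoms: none
Why: Claisen–Schmidt condensation, in which the methyl ketone enolate adds to the non-enolisable aldehyde and E1cB loss of water gives the conjugated enone with the thermodynamically favoured E geometry.

Step 5
Reactants: 9 (E)-1-(2-hydroxy-3,4,5,6-tetramethoxyphenyl)-3-(4-methoxyphenyl)prop-2-en-1-one
Product: 11 3-hydroxy-5,6,7,8-tetramethoxy-2-(4-methoxyphenyl)-4H-chromen-4-one, via trans-dihydroflavonol 10 (not isolated)
Conditions: 30% H2O2 (4 equiv), 2 M NaOH aq (excess), MeOH–THF, 0 °C to rt; then dil. HCl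
Reagents that add atoms: hydrogen peroxide OO
Why: This is the Algar–Flynn–Oyamada reaction, the standard conversion of 2'-hydroxychalcones into flavonols: the 2'-phenoxide of 9 adds to the enone β-carbon (the future C2) to form the O1–C2 bond and the enolate carbon so produced (the future C3) takes an electrophilic oxygen from H2O2 to form the C3–O bond, the variant through Weitz–Scheffer epoxidation and phenoxide opening of the epoxide at its benzylic carbon leading to the same compound. Ring C closes in the 6-endo-trig mode (6-endo-tet in the epoxide variant) to the racemic trans-dihydroflavonol 10, whose aryl and hydroxyl groups are both equatorial, and excess alkaline peroxide dehydrogenates 10 through its enolate to the flavonol 11. No stereocentre has to be controlled, because C2 and C3 of 10 end as the C2=C3 double bond. The selectivity that the step needs is closure at the β-carbon (six-membered ring) in preference to 5-exo closure at the α-carbon, which gives the aurone and is the pathway that a 6'-methoxyl beside the ketone is known to encourage. In 9 the 4-methoxyphenyl group makes the β-carbon the benzylic, cation-stabilised and therefore more electrophilic terminus, and cold dilute peroxide with a large excess of hydroxide should keep the conjugate closure ahead of epoxidation, though some aurone is to be expected and would be removed by chromatography. The rest of the substrate cannot interfere: there is a single phenol, ring A has no free position and the C3 hydroxyl is delivered unprotected.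

Step 6
Reactants: 11 3-hydroxy-5,6,7,8-tetramethoxy-2-(4-methoxyphenyl)-4H-chromen-4-one
Product: 12 3,5-dihydroxy-6,7,8-trimethoxy-2-(4-methoxyphenyl)-4H-chromen-4-one (3,5-dihydroxy-6,7,8,4'-tetramethoxyflavone)
Conditions: BCl3 (3 equiv), CH2Cl2, −78 to 0 °C; then aq. HCl–MeOH, 50 °C
Reagents that add atoms: none
Why: Chelation-directed aryl methyl ether cleavage, in which boron held at the C4 carbonyl oxygen reaches only the peri 5-methoxyl through a six-membered chelate and chloride removes that methyl as CH3Cl, while the 6-, 7-, 8- and 4'-methoxyls have no carbonyl neighbour and the C3 hydroxyl only consumes one equivalent of BCl3 as a borate that is hydrolysed on work-up.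

**Compound list**

1 | 2,6-dimethoxy-1,4-benzoquinone | COC1=CC(=O)C=C(OC)C1=O | starting material
2 | 3,5-dimethoxybenzene-1,2,4-triyl triacetate | CC(=O)Oc1cc(OC)c(OC(C)=O)c(OC)c1OC(C)=O | intermediate
3 | 3,5-dimethoxybenzene-1,2,4-triol (not isolated) | COc1cc(O)c(O)c(OC)c1O | intermediate
4 | 1,2,3,4,5-pentamethoxybenzene | COc1cc(OC)c(OC)c(OC)c1OC | intermediate
5 | acetyl chloride | CC(Cl)=O | starting material
6 | 2,3,4,5,6-pentamethoxyacetophenone (not isolated) | CC(=O)c1c(OC)c(OC)c(OC)c(OC)c1OC | intermediate
7 | 1-(2-hydroxy-3,4,5,6-tetramethoxyphenyl)ethan-1-one | CC(=O)c1c(O)c(OC)c(OC)c(OC)c1OC | intermediate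
8 | 4-methoxybenzaldehyde | COc1ccc(C=O)cc1 | starting material
9 | (E)-1-(2-hydroxy-3,4,5,6-tetramethoxyphenyl)-3-(4-methoxyphenyl)prop-2-en-1-one | COc1ccc(/C=C/C(=O)c2c(O)c(OC)c(OC)c(OC)c2OC)cc1 | intermediate
10 | rac-(2R,3R)-3-hydroxy-5,6,7,8-tetramethoxy-2-(4-methoxyphenyl)-2,3-dihydro-4H-chromen-4-one (trans-dihydroflavonol, not isolated) | COc1ccc([C@H]2Oc3c(OC)c(OC)c(OC)c(OC)c3C(=O)[C@@H]2O)cc1 | intermediate
11 | 3-hydroxy-5,6,7,8-tetramethoxy-2-(4-methoxyphenyl)-4H-chromen-4-one | COc1ccc(-c2oc3c(OC)c(OC)c(OC)c(OC)c3c(=O)c2O)cc1 | intermediate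
12 | 3,5-dihydroxy-6,7,8-trimethoxy-2-(4-methoxyphenyl)-4H-chromen-4-one | COc1ccc(-c2oc3c(OC)c(OC)c(OC)c(O)c3c(=O)c2O)cc1 | target

**Step count and risks**

Total step count: 6. Longest linear sequence: 6 steps (1 → 2 → 4 → 7 → 9 → 11 → 12).

Steps most likely to fail, riskiest first:

Risk 1, step 5. After epoxidation of the enone, the phenoxide may close onto the α-carbon (5-exo), the course favoured by the 6'-methoxyl, so that material is diverted to the aurone; oxidation may also stall at 10. The fallback sets out from 9 and closes ring C in a way that offers no choice of ring size. Catalytic I2 in DMSO at 130 °C (oxa-Michael closure, α-iodination, loss of HI) should give 5,6,7,8,4'-pentamethoxyflavone F1 (tangeretin). C3 of F1 is then deprotonated with LiN(iPr)2 in THF at −78 °C and trapped with B(OMe)3 to give the dimethyl C3-boronate F2 (not isolated). Oxidation of the C–B bond with H2O2/AcOH returns the sequence to the route at 11.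

Risk 2, step 6. Further methyl groups may be lost, since the borate of the freed 5-hydroxyl can deliver the reagent to the neighbouring 6-methoxyl, or the reaction may stop short because the C3 hydroxyl ties up the carbonyl. The fallback sets out from 7 and differentiates the 5-oxygen before ring closure, so that the last step is a neutral hydrogenolysis and any over-cleaved material is removed at a cheap early stage. BCl3 (excess, CH2Cl2, 0 °C to rt) cleaves the second carbonyl-flanking methoxyl to give 1-(2,6-dihydroxy-3,4,5-trimethoxyphenyl)ethan-1-one F3. One equivalent of benzyl bromide with K2CO3 in acetone alkylates one of the two equivalent phenols (the other stays hydrogen-bonded to the carbonyl) to give 1-[2-(benzyloxy)-6-hydroxy-3,4,5-trimethoxyphenyl]ethan-1-one F4. Claisen–Schmidt condensation with 8 (KOH, EtOH) gives the benzyloxy chalcone F5. Alkaline H2O2 as in step 5 takes it through the trans-dihydroflavonol F6 (not isolated) to 5-(benzyloxy)-3-hydroxy-6,7,8-trimethoxy-2-(4-methoxyphenyl)-4H-chromen-4-one F7. Hydrogenolysis (H2, Pd/C, EtOAc) removes the benzyl group and arrives at 12.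

Risk 3, step 3. With AlCl3 the electron-rich pentaether may lose methyl groups before or beyond the intended one, and acylation at the position flanked by two methoxyls may be slow. The fallback sets out from 4 and separates C–C bond formation from ether cleavage. n-BuLi in THF at 0 °C removes the single ring hydrogen (directed ortho-metalation between two methoxyls) to give (pentamethoxyphenyl)lithium F8 (not isolated). Acylation with N-methoxy-N-methylacetamide gives 6, now isolated. BCl3 (1.1 equiv, CH2Cl2, −78 to 0 °C) then cleaves one of its two equivalent ortho methoxyls and returns to the route at 7.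

**Further compounds**

F1 | step 5 | 5,6,7,8-tetramethoxy-2-(4-methoxyphenyl)-4H-chromen-4-one (5,6,7,8,4'-pentamethoxyflavone) | COc1ccc(-c2cc(=O)c3c(OC)c(OC)c(OC)c(OC)c3o2)cc1
F2 | step 5 | dimethyl [5,6,7,8-tetramethoxy-2-(4-methoxyphenyl)-4-oxo-4H-chromen-3-yl]boronate | COB(OC)c1c(-c2ccc(OC)cc2)oc2c(OC)c(OC)c(OC)c(OC)c2c1=O
F3 | step 6 | 1-(2,6-dihydroxy-3,4,5-trimethoxyphenyl)ethan-1-one | CC(=O)c1c(O)c(OC)c(OC)c(OC)c1O
F4 | step 6 | 1-[2-(benzyloxy)-6-hydroxy-3,4,5-trimethoxyphenyl]ethan-1-one | CC(=O)c1c(O)c(OC)c(OC)c(OC)c1OCc1ccccc1
F5 | step 6 | (E)-1-[2-(benzyloxy)-6-hydroxy-3,4,5-trimethoxyphenyl]-3-(4-methoxyphenyl)prop-2-en-1-one | COc1ccc(/C=C/C(=O)c2c(O)c(OC)c(OC)c(OC)c2OCc2ccccc2)cc1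
F6 | step 6 | rac-(2R,3R)-5-(benzyloxy)-3-hydroxy-6,7,8-trimethoxy-2-(4-methoxyphenyl)-2,3-dihydro-4H-chromen-4-one | COc1ccc([C@H]2Oc3c(OC)c(OC)c(OC)c(OCc4ccccc4)c3C(=O)[C@@H]2O)cc1
F7 | step 6 | 5-(benzyloxy)-3-hydroxy-6,7,8-trimethoxy-2-(4-methoxyphenyl)-4H-chromen-4-one | COc1ccc(-c2oc3c(OC)c(OC)c(OC)c(OCc4ccccc4)c3c(=O)c2O)cc1
F8 | step 3 | (pentamethoxyphenyl)lithium | [Li]c1c(OC)c(OC)c(OC)c(OC)c1OC
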